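**Plan**

- Retrosynthetic cuts, in order: the C3–CH2CO2H bond (silyl ketene acetal on a cyclic peroxycarbenium ion); the C5–O bond of the peroxide (hydrogen peroxide opening of an oxetane with inversion); the ring bond between C4 and C5 of the dioxolane (carbene C–H insertion); the ether C–O bond and one chain C–C bond.
- Forward: (R)-12-phenyldodecan-2-ol is O-alkylated and turned into an alpha-alkoxy diazoketone; Rh2(OAc)4 closes an oxolan-3-one (temporary ring 1) by the C4–C5 bond; SmI2 cuts the tether C–O bond; an oxetane (temporary ring 2) relays C5 to the hydroperoxide; the 1,2-dioxolane (ring 3) closes on the ketone and receives the acetate arm last.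
- Enabling feature: the tertiary C5–H of the sec-alkyl ether is alpha to oxygen and stands 1,5 to the diazo carbon (future C4) across the O–CH2–C(=O) tether, so insertion makes a five-membered ring; the tether CH2 and C=O carbons become the C3 methyl group and C3.
- Stereochemistry: C5 derives from commercial (R)-but-3-yn-2-ol, passes into the quaternary centre with retention in the insertion and is inverted once in the oxetane perhydrolysis, giving (5S). C3 (3R, acetate arm trans to the phenyldecyl chain, ring methyls trans) is set in the peroxycarbenium addition of step 12, under weak substrate control with removal of the epimer.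

Key step: step 5

**Route**

Step 1
Reactants: 1 (R)-but-3-yn-2-ol; 2 (8-bromooctyl)benzene
Product: 4 (R)-12-phenyldodec-3-yn-2-ol, via dilithium alkoxide-acetylide 3 (not isolated)
Conditions: n-BuLi (2.1 equiv), THF–DMPU, −78 → 0 °C; then 2, 0 °C → rt; H2O
Reagents that add atoms: none
Why: Double deprotonation gives the O,C-dilithio species, whose acetylide carbon displaces the primary bromide (SN2 alkylation of an acetylide) while the alkoxide stays inert, so the (R) carbinol centre is carried through untouched.

Step 2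
Reactants: 4 (R)-12-phenyldodec-3-yn-2-ol
Product: 5 (R)-12-phenyldodecan-2-ol
Conditions: H2 (1 atm), Pd/C, EtOAc, rt
Reagents that add atoms: none
Why: Catalytic hydrogenation saturates the alkyne to the alkane without breaking the C–O bond, so the configuration of the carbinol carbon is kept and the phenyl ring is not reduced under these mild conditions.

Step 3
Reactants: 5 (R)-12-phenyldodecan-2-ol; 6 bromoacetic acid
Product: 7 2-{[(2R)-12-phenyldodecan-2-yl]oxy}acetic acid
Conditions: NaH (2.5 equiv), THF, 0 °C → reflux; then aq. HCl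
Reagents that add atoms: none
Why: Williamson ether synthesis: the sodium alkoxide of 5 displaces bromide from sodium bromoacetate, an electrophile that cannot eliminate, and no bond to the stereocentre is broken.

Step 4
Reactants: 7 2-{[(2R)-12-phenyldodecan-2-yl]oxy}acetic acid
Product: 9 1-diazo-3-{[(2R)-12-phenyldodecan-2-yl]oxy}propan-2-one, via acid chloride 8 (not isolated)
Conditions: (COCl)2, DMF (cat.), CH2Cl2, 0 °C → rt, evaporate; then CH2N2 (3 equiv), Et2O, 0 °C
Reagents that add atoms: diazomethane, C=[N+]=[N-]; oxalyl chloride, O=C(Cl)C(=O)Cl (chlorine of 8 only)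
Why: The acid chloride acylates diazomethane (first stage of the Arndt–Eistert sequence) and a further equivalent of diazomethane takes up HCl, which gives the alpha-diazoketone with the ether stereocentre untouched.

Step 5
Reactants: 9 1-diazo-3-{[(2R)-12-phenyldodecan-2-yl]oxy}propan-2-one
Product: 10 (5R)-5-methyl-5-(10-phenyldecyl)oxolan-3-one
Conditions: Rh2(OAc)4 (1 mol %), CH2Cl2 (0.01 M), rt, 9 added over several hours
Reagents that add atoms: none
Why: Rh2(OAc)4 extrudes N2 from 9 and the catalyst-bound, electrophilic carbene carbon (the future C4) inserts into the C5–H bond in one concerted three-centre step. The closest known reaction type is the intramolecular C–H insertion of alpha-alkoxy-alpha'-diazoketones to oxolan-3-ones. The oxolanone ring closes in the 1,5 mode (five-membered transition state through C(=O)–CH2–O), the only low-strain mode open to this tether. The quaternary centre C5 keeps the spatial arrangement of the (R) carbinol because the C–C bond forms on the side from which hydrogen departs (retention). The step needs insertion at C5–H in preference to oxonium ylide formation at the ether oxygen, to 1,6-insertion into the methyl or chain CH2 and to carbene dimerisation; C5–H is the only tertiary, oxygen-activated C–H and the only one 1,5 to the carbene carbon, and slow addition at high dilution suppresses dimerisation.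

Step 6
Reactants: 10 (5R)-5-methyl-5-(10-phenyldecyl)oxolan-3-one
Product: 12 (4R)-4-methyl-14-phenyltetradecane-2,4-diol (both C2 epimers), via beta-hydroxy ketone 11 (not isolated)
Conditions: SmI2 (2.2 equiv), THF–MeOH, −78 °C; then NaBH4, −78 → 0 °C
Reagents that add atoms: none
Why: Two-electron reduction of the ketone by SmI2 expels the alpha-alkoxy group (reductive cleavage of an alpha-alkoxy ketone), which turns the tether CH2 into the future C3 methyl group and frees the tertiary alcohol without touching C5, and NaBH4 then reduces the ketone so that the retro-aldol-prone aldol 11 is not handled; the new secondary carbinol is a mixture that is oxidised again in step 10.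

Step 7
Reactants: 12 (4R)-4-methyl-14-phenyltetradecane-2,4-diol
Product: 14 (2R)-2,4-dimethyl-2-(10-phenyldecyl)oxetane (both C4 epimers), via secondary monotosylate 13 (not isolated)
Conditions: TsCl (1.1 equiv), pyridine, 0 °C; then KOt-Bu, THF, 0 °C → rt
Reagents that add atoms: p-toluenesulfonyl chloride, Cc1ccc(cc1)S(Cl)(=O)=O (atoms of 13 only; none stay in 14)
Why: The secondary hydroxyl is sulfonylated selectively over the tertiary one and the tertiary alkoxide then closes the ring by 4-exo-tet Williamson displacement, so the C–O bond of the quaternary centre stays intact (retention) and only the immaterial secondary centre is inverted.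

Step 8
Reactants: 14 (2R)-2,4-dimethyl-2-(10-phenyldecyl)oxetane
Product: 15 (4S)-4-hydroperoxy-4-methyl-14-phenyltetradecan-2-ol (both C2 epimers)
Conditions: H2O2 (anhydrous, in Et2O, 5 equiv), TMSOTf (0.2 equiv), Et2O, −78 → 0 °C
Reagents that add atoms: hydrogen peroxide, OO
Why: The Lewis acid activated oxetane is opened by hydrogen peroxide at the more substituted carbon in an SN2-like, strain-driven substitution with inversion, which converts the (R) tertiary ether carbon into the (S) tertiary hydroperoxide carbon, the C5 of the target.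

Step 9
Reactants: 15 (4S)-4-hydroperoxy-4-methyl-14-phenyltetradecan-2-ol
Product: 16 (4S)-4-[(2-methoxypropan-2-yl)peroxy]-4-methyl-14-phenyltetradecan-2-ol
Conditions: 2-methoxypropene (1.1 equiv), PPTS (cat.), CH2Cl2, 0 °C
Reagents that add atoms: 2-methoxypropene, COC(C)=C
Why: Under mild acid the hydroperoxide, the more acidic and more nucleophilic O–H group, adds to the enol ether to give the 2-methoxypropan-2-yl peroxyketal, which masks the O–O–H during the oxidation that follows.

Step 10
Reactants: 16 (4S)-4-[(2-methoxypropan-2-yl)peroxy]-4-methyl-14-phenyltetradecan-2-ol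
Product: 17 (4S)-4-[(2-methoxypropan-2-yl)peroxy]-4-methyl-14-phenyltetradecan-2-one
Conditions: Dess–Martin periodinane, NaHCO3, CH2Cl2, 0 °C → rt
Reagents that add atoms: none
Why: Dess–Martin oxidation converts the secondary alcohol into the methyl ketone under buffered, non-reducing conditions that leave the peroxyketal and the tertiary peroxide centre untouched.

Step 11
Reactants: 17 (4S)-4-[(2-methoxypropan-2-yl)peroxy]-4-methyl-14-phenyltetradecan-2-one
Product: 19 (5S)-3-methoxy-3,5-dimethyl-5-(10-phenyldecyl)-1,2-dioxolane (both C3 epimers), via hydroperoxy ketone 18 (not isolated)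
Conditions: PPTS (cat.), MeOH, 4 Å molecular sieves, rt
Reagents that add atoms: methanol, CO
Why: Acid methanolysis removes the peroxyketal, the freed hydroperoxide adds to the ketone in a 5-exo-trig closure and the cyclic hemiperoxyketal is exchanged to the methyl peroxyketal; C3 forms as an epimeric mixture that is of no consequence because this carbon is made planar in step 12.

Step 12
Reactants: 19 (5S)-3-methoxy-3,5-dimethyl-5-(10-phenyldecyl)-1,2-dioxolane; 20 tert-butyl[(1-methoxyethenyl)oxy]dimethylsilane
Product: 22 methyl 2-[(3R,5S)-3,5-dimethyl-5-(10-phenyldecyl)-1,2-dioxolan-3-yl]acetate, via peroxycarbenium ion 21 (not isolated)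
Conditions: TiCl4 (1.1 equiv), 20 (2 equiv), CH2Cl2, −78 °C; chromatographic removal of the C3 epimer
Reagents that add atoms: none
Why: TiCl4 ionises the C3–OMe bond to the cyclic peroxycarbenium ion 21, which is trapped by the silyl ketene acetal (Mukaiyama-type addition to an oxocarbenium ion); C3 is set under substrate control by attack anti to the longer C5 substituent, which puts the acetate arm trans to the phenyldecyl chain as in the target, but because the bias between methyl and chain CH2 should be weak the C3 epimer is removed at this ester stage.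

Step 13
Reactants: 22 methyl 2-[(3R,5S)-3,5-dimethyl-5-(10-phenyldecyl)-1,2-dioxolan-3-yl]acetate
Product: 23 andavadoic acid (2-[(3R,5S)-3,5-dimethyl-5-(10-phenyldecyl)-1,2-dioxolan-3-yl]acetic acid)
Conditions: LiOH, THF–H2O, 0 °C → rt; then aq. HCl to pH 3
Reagents that add atoms: lithium hydroxide, [Li+].[OH-]
Why: Saponification of the methyl ester; the tetrasubstituted dioxolane carries no hydrogen on its O-bearing carbons, so base-induced Kornblum–DeLaMare cleavage cannot occur and both stereocentres are untouched.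

**Compound list**

1 | (R)-but-3-yn-2-ol | C[C@@H](O)C#C | starting material
2 | (8-bromooctyl)benzene | BrCCCCCCCCc1ccccc1 | starting material
3 | dilithium alkoxide-acetylide of 1 (not isolated) | C[C@@H](O[Li])C#C[Li] | intermediate
4 | (R)-12-phenyldodec-3-yn-2-ol | C[C@@H](O)C#CCCCCCCCCc1ccccc1 | intermediate
5 | (R)-12-phenyldodecan-2-ol | C[C@@H](O)CCCCCCCCCCc1ccccc1 | intermediate
6 | bromoacetic acid | OC(=O)CBr | starting material
7 | 2-{[(2R)-12-phenyldodecan-2-yl]oxy}acetic acid | C[C@@H](OCC(=O)O)CCCCCCCCCCc1ccccc1 | intermediate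
8 | 2-{[(2R)-12-phenyldodecan-2-yl]oxy}acetyl chloride (not isolated) | C[C@@H](OCC(=O)Cl)CCCCCCCCCCc1ccccc1 | intermediate
9 | 1-diazo-3-{[(2R)-12-phenyldodecan-2-yl]oxy}propan-2-one | C[C@@H](OCC(=O)C=[N+]=[N-])CCCCCCCCCCc1ccccc1 | intermediate
10 | (5R)-5-methyl-5-(10-phenyldecyl)oxolan-3-one | C[C@@]1(CCCCCCCCCCc2ccccc2)CC(=O)CO1 | intermediate
11 | (4R)-4-hydroxy-4-methyl-14-phenyltetradecan-2-one (not isolated) | C[C@@](O)(CCCCCCCCCCc1ccccc1)CC(C)=O | intermediate
12 | (4R)-4-methyl-14-phenyltetradecane-2,4-diol, both C2 epimers | C[C@@](O)(CCCCCCCCCCc1ccccc1)CC(C)O | intermediate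
13 | (4R)-4-hydroxy-4-methyl-14-phenyltetradecan-2-yl 4-methylbenzenesulfonate, both C2 epimers (not isolated) | C[C@@](O)(CCCCCCCCCCc1ccccc1)CC(C)OS(=O)(=O)c1ccc(C)cc1 | intermediate
14 | (2R)-2,4-dimethyl-2-(10-phenyldecyl)oxetane, both C4 epimers | C[C@@]1(CCCCCCCCCCc2ccccc2)CC(C)O1 | intermediate
15 | (4S)-4-hydroperoxy-4-methyl-14-phenyltetradecan-2-ol, both C2 epimers | C[C@](OO)(CCCCCCCCCCc1ccccc1)CC(C)O | intermediate
16 | (4S)-4-[(2-methoxypropan-2-yl)peroxy]-4-methyl-14-phenyltetradecan-2-ol, both C2 epimers | C[C@](OOC(C)(C)OC)(CCCCCCCCCCc1ccccc1)CC(C)O | intermediate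
17 | (4S)-4-[(2-methoxypropan-2-yl)peroxy]-4-methyl-14-phenyltetradecan-2-one | C[C@](OOC(C)(C)OC)(CCCCCCCCCCc1ccccc1)CC(C)=O | intermediate
18 | (4S)-4-hydroperoxy-4-methyl-14-phenyltetradecan-2-one (not isolated) | C[C@](OO)(CCCCCCCCCCc1ccccc1)CC(C)=O | intermediate
19 | (5S)-3-methoxy-3,5-dimethyl-5-(10-phenyldecyl)-1,2-dioxolane, both C3 epimers | C[C@]1(CCCCCCCCCCc2ccccc2)CC(C)(OC)OO1 | intermediate
20 | tert-butyl[(1-methoxyethenyl)oxy]dimethylsilane | C=C(OC)O[Si](C)(C)C(C)(C)C | starting material
21 | (5S)-3,5-dimethyl-5-(10-phenyldecyl)-4,5-dihydro-1,2-dioxol-2-ium, the cyclic peroxycarbenium ion (not isolated) | C[C@]1(CCCCCCCCCCc2ccccc2)CC(C)=[O+]O1 | intermediate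
22 | methyl 2-[(3R,5S)-3,5-dimethyl-5-(10-phenyldecyl)-1,2-dioxolan-3-yl]acetate | C[C@]1(CCCCCCCCCCc2ccccc2)C[C@](C)(CC(=O)OC)OO1 | intermediate
23 | andavadoic acid, 2-[(3R,5S)-3,5-dimethyl-5-(10-phenyldecyl)-1,2-dioxolan-3-yl]acetic acid | C[C@]1(CCCCCCCCCCc2ccccc2)C[C@](C)(CC(=O)O)OO1 | target

**Step count and risks**

Total step count: 13. Longest linear sequence: 13 steps (1 to 23).

Steps most likely to fail:

1. Step 12. Both faces of the planar peroxycarbenium ion may be attacked at similar rates, because the controlling C5 centre differs only in methyl against the CH2 of the chain, so facial selectivity at C3 may be poor. The fallback replaces cation trapping by a reagent-controlled epoxidation and a stereospecific ring closure; it sets out from 17 and comes back at 23.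
   - Horner–Wadsworth–Emmons olefination of 17 ((EtO)2P(O)CH2CO2Et, NaH, THF, 0 °C, E isomer separated) should give ethyl (2E,5S)-5-[(2-methoxypropan-2-yl)peroxy]-3,5-dimethyl-15-phenylpentadec-2-enoate F1.
   - DIBAL-H (CH2Cl2, −78 °C) should give (2E,5S)-5-[(2-methoxypropan-2-yl)peroxy]-3,5-dimethyl-15-phenylpentadec-2-en-1-ol F2.
   - Sharpless asymmetric epoxidation (Ti(Oi-Pr)4, L-(+)-diethyl tartrate, t-BuOOH, 4 Å sieves, CH2Cl2, −20 °C) should give [(2S,3S)-3-{(2S)-2-[(2-methoxypropan-2-yl)peroxy]-2-methyl-12-phenyldodecyl}-3-methyloxiran-2-yl]methanol F3 under reagent control.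
   - PPTS in MeOH, then camphorsulfonic acid in CH2Cl2, frees the hydroperoxide, which opens the epoxide 5-exo at its tertiary carbon with inversion. This fixes C3 in (1S)-1-[(3R,5S)-3,5-dimethyl-5-(10-phenyldecyl)-1,2-dioxolan-3-yl]ethane-1,2-diol F4.
   - NaIO4 (THF–H2O) cleaves the glycol to (3R,5S)-3,5-dimethyl-5-(10-phenyldecyl)-1,2-dioxolane-3-carbaldehyde F5.
   - Wittig reaction with Ph3P=CHOMe gives (3R,5S)-3-(2-methoxyethenyl)-3,5-dimethyl-5-(10-phenyldecyl)-1,2-dioxolane F6, and mild aqueous acid hydrolyses it to 2-[(3R,5S)-3,5-dimethyl-5-(10-phenyldecyl)-1,2-dioxolan-3-yl]acetaldehyde F7.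
   - Pinnick oxidation (NaClO2, NaH2PO4, 2-methylbut-2-ene) gives 23.

2. Step 7. The tertiary alkoxide next to a secondary sulfonate may undergo Grob-type fragmentation or E2 elimination faster than the 4-exo ring closure. The fallback builds the four-membered ring by acyl C–O closure, where no such fragmentation is open; it sets out from 10 and comes back at 14.
   - Baeyer–Villiger oxidation of 10 (m-CPBA, NaHCO3, CH2Cl2), with migration of the alkoxymethyl carbon, should give (6R)-6-methyl-6-(10-phenyldecyl)-1,3-dioxan-4-one F8.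
   - LiOH (THF–H2O) releases formaldehyde and gives (3R)-3-hydroxy-3-methyl-13-phenyltridecanoic acid F9.
   - PhSO2Cl in pyridine activates the carboxyl group and closes (4R)-4-methyl-4-(10-phenyldecyl)oxetan-2-one F10 with the C–O bond of the stereocentre intact.
   - Cp2TiMe2 (toluene, 75 °C) methylenates the lactone carbonyl to (2R)-2-methyl-4-methylidene-2-(10-phenyldecyl)oxetane F11.
   - Hydrogenation of the enol ether (H2, Pd/C, Et3N, EtOAc) gives 14.

3. Step 5. The metal carbene may be diverted by attack on the ether oxygen (oxonium ylide followed by 1,2-shift), by dimerisation or by insertion at a more remote C–H. The fallback forms the same quaternary carbinol by lithiation–borylation; it sets out from 5 and comes back at 11.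
   - Acylation of 5 with 2,4,6-tri(propan-2-yl)benzoyl chloride (pyridine, DMAP; retention) gives (2R)-12-phenyldodecan-2-yl 2,4,6-tri(propan-2-yl)benzoate F12.
   - Deprotonation with s-BuLi/TMEDA (cyclopentyl methyl ether, −60 °C) gives a configurationally stable alpha-oxy organolithium, which is trapped with 2-methylallylboronic acid pinacol ester with retention. Warming triggers the 1,2-metallate shift with inversion at carbon and gives 2-[(4S)-2,4-dimethyl-14-phenyltetradec-1-en-4-yl]-4,4,5,5-tetramethyl-1,3,2-dioxaborolane F13.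
   - Oxidation (NaOH, H2O2; retention) gives (4R)-2,4-dimethyl-14-phenyltetradec-1-en-4-ol F14.
   - Ozonolysis (O3, CH2Cl2, −78 °C; Me2S) gives 11, which is reduced to 12 with NaBH4 as in the second half of step 6.

**Further compounds**

F1 | step 12 | ethyl (2E,5S)-5-[(2-methoxypropan-2-yl)peroxy]-3,5-dimethyl-15-phenylpentadec-2-enoate | CCOC(=O)/C=C(\C)C[C@@](C)(OOC(C)(C)OC)CCCCCCCCCCc1ccccc1
F2 | step 12 | (2E,5S)-5-[(2-methoxypropan-2-yl)peroxy]-3,5-dimethyl-15-phenylpentadec-2-en-1-ol | OC/C=C(\C)C[C@@](C)(OOC(C)(C)OC)CCCCCCCCCCc1ccccc1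
F3 | step 12 | [(2S,3S)-3-{(2S)-2-[(2-methoxypropan-2-yl)peroxy]-2-methyl-12-phenyldodecyl}-3-methyloxiran-2-yl]methanol | OC[C@@H]1O[C@@]1(C)C[C@@](C)(OOC(C)(C)OC)CCCCCCCCCCc1ccccc1
F4 | step 12 | (1S)-1-[(3R,5S)-3,5-dimethyl-5-(10-phenyldecyl)-1,2-dioxolan-3-yl]ethane-1,2-diol | C[C@]1(CCCCCCCCCCc2ccccc2)C[C@](C)([C@@H](O)CO)OO1
F5 | step 12 | (3R,5S)-3,5-dimethyl-5-(10-phenyldecyl)-1,2-dioxolane-3-carbaldehyde | C[C@]1(CCCCCCCCCCc2ccccc2)C[C@](C)(C=O)OO1
F6 | step 12 | (3R,5S)-3-(2-methoxyethenyl)-3,5-dimethyl-5-(10-phenyldecyl)-1,2-dioxolane, E/Z mixture | C[C@]1(CCCCCCCCCCc2ccccc2)C[C@](C)(C=COC)OO1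
F7 | step 12 | 2-[(3R,5S)-3,5-dimethyl-5-(10-phenyldecyl)-1,2-dioxolan-3-yl]acetaldehyde | C[C@]1(CCCCCCCCCCc2ccccc2)C[C@](C)(CC=O)OO1
F8 | step 7 | (6R)-6-methyl-6-(10-phenyldecyl)-1,3-dioxan-4-one | C[C@@]1(CCCCCCCCCCc2ccccc2)CC(=O)OCO1
F9 | step 7 | (3R)-3-hydroxy-3-methyl-13-phenyltridecanoic acid | C[C@@](O)(CCCCCCCCCCc1ccccc1)CC(=O)O
F10 | step 7 | (4R)-4-methyl-4-(10-phenyldecyl)oxetan-2-one | C[C@@]1(CCCCCCCCCCc2ccccc2)CC(=O)O1
F11 | step 7 | (2R)-2-methyl-4-methylidene-2-(10-phenyldecyl)oxetane | C[C@@]1(CCCCCCCCCCc2ccccc2)CC(=C)O1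
F12 | step 5 | (2R)-12-phenyldodecan-2-yl 2,4,6-tri(propan-2-yl)benzoate | C[C@@H](OC(=O)c1c(C(C)C)cc(C(C)C)cc1C(C)C)CCCCCCCCCCc1ccccc1
F13 | step 5 | 2-[(4S)-2,4-dimethyl-14-phenyltetradec-1-en-4-yl]-4,4,5,5-tetramethyl-1,3,2-dioxaborolane | C[C@](B1OC(C)(C)C(C)(C)O1)(CC(C)=C)CCCCCCCCCCc1ccccc1
F14 | step 5 | (4R)-2,4-dimethyl-14-phenyltetradec-1-en-4-ol | C[C@](O)(CC(C)=C)CCCCCCCCCCc1ccccc1
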